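## Retrosynthetic overview

1. The oxolane ring is formed last: the benzylic C2–O bond is closed by SN1 cycloetherification of the tetraol obtained by hydride reduction of a trans α-(aryl-hydroxymethyl)-β-(arylmethyl)-γ-butyrolactone.
2. That lactone comes from an aldol addition of the (R)-β-(arylmethyl)-γ-butyrolactone enolate to 3,4,5-trimethoxybenzaldehyde, which sets the future C3.
3. The (R)-lactone comes from an enantioselective ring-expansion carbonylation of a prochiral 3-(arylmethyl)oxetane: CO goes into one of two enantiotopic C–O bonds, the four-membered ring becomes five-membered, and the first stereocentre is set.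
4. The oxetane comes from a nickel cross-electrophile coupling of 3-(bromomethyl)oxetane with 4-bromo-2-methoxyphenyl pivalate, itself made from 2-bromophenol.
5. The aldehyde comes from p-cresol (bromination/hydrolysis, then methoxylation/methylation). Ring order: oxetane (bought), then γ-lactone, then oxolane.

Assumption: the (R,R) salen antipode in step 6 is taken to give the (R)-lactone; if the first analytical run shows the opposite sense, the (S,S) ligand is used with no other change.

## Route

**Step 1**
Reactants: 1 4-methylphenol (p-cresol)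
Product: 4 3,5-dibromo-4-hydroxybenzaldehyde, via 2,6-dibromo-4-methylphenol 2 (not isolated), via 2,6-dibromo-4-(dibromomethyl)phenol 3 (not isolated)
Conditions: Br2 (2 equiv), o-dichlorobenzene, 35 °C; Br2 (2 equiv), 155 °C; then H2O, 100 °C
Reagents that add atoms: bromine, BrBr; water, O
Why: Electrophilic ring bromination at both positions ortho to OH, thermal side-chain dibromination of the para-methyl group and hydrolysis of the benzal bromide to the aldehyde, an established one-pot sequence for p-cresol.

**Step 2**
Reactants: 4 3,5-dibromo-4-hydroxybenzaldehyde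
Product: 6 3,4,5-trimethoxybenzaldehyde, via sodium 4-formyl-2,6-dimethoxyphenolate 5 (not isolated)
Conditions: NaOMe (4 equiv), CuCl (5 mol %), DMF/MeOH, 110 °C; MeOH distilled off; then Me2SO4 (2 equiv), 60 °C
Reagents that add atoms: sodium methoxide, [Na+].[O-]C; dimethyl sulfate, COS(=O)(=O)OC
Why: Copper-catalysed Ullmann-type methoxylation of both aryl bromides, followed by Williamson O-methylation of the phenolate in the same pot.

**Step 3**
Reactants: 7 2-bromophenol
Product: 8 2-methoxyphenol
Conditions: NaOMe (3 equiv), CuCl (5 mol %), DMF/MeOH, 110 °C; aq HCl work-up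
Reagents that add atoms: sodium methoxide, [Na+].[O-]C
Why: The same copper-catalysed Ullmann methoxylation, which tolerates an ortho phenolate and avoids the over-methylation of a catechol mono-alkylation.

**Step 4**
Reactants: 8 2-methoxyphenol
Product: 10 4-bromo-2-methoxyphenyl 2,2-dimethylpropanoate (pivalate), via 4-bromo-2-methoxyphenol 9 (not isolated)
Conditions: NBS (1.0 equiv), MeCN, 0 °C; then Et3N (3 equiv), t-BuCOCl (2 equiv), DMAP (5 mol %), 0 °C to rt
Reagents that add atoms: N-bromosuccinimide, O=C1CCC(=O)N1Br; pivaloyl chloride, CC(C)(C)C(=O)Cl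
Why: Electrophilic bromination goes para to the free OH (the stronger director), and only then is the phenol acylated, since an acylated phenol would direct para to OMe.

**Step 5**
Reactants: 10 4-bromo-2-methoxyphenyl 2,2-dimethylpropanoate; 11 3-(bromomethyl)oxetane
Product: 12 3-{[3-methoxy-4-(2,2-dimethylpropanoyloxy)phenyl]methyl}oxetane
Conditions: NiBr2(dme) (10 mol %), 4,4'-di-tert-butyl-2,2'-bipyridine (10 mol %), NaI (25 mol %), Zn (2 equiv), DMA, 60 °C
Reagents that add atoms: none
Why: Nickel-catalysed reductive cross-electrophile coupling: the aryl bromide adds to low-valent nickel, the primary alkyl radical from 11 is captured and reductive elimination forms the aryl–CH2 bond, while the pivalate and the oxetane are inert to Zn/Ni at 60 °C.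

**Step 6**
Reactants: 12 3-{[3-methoxy-4-(2,2-dimethylpropanoyloxy)phenyl]methyl}oxetane
Product: 13 (4R)-4-{[3-methoxy-4-(2,2-dimethylpropanoyloxy)phenyl]methyl}oxolan-2-one
Conditions: [(salen)Cr(THF)2][Co(CO)4] (5 mol %; salen = dianion of (R,R)-N,N'-bis(3,5-di-tert-butylsalicylidene)cyclohexane-1,2-diamine), CO (60 bar), 1,2-dimethoxyethane, 60 °C
Reagents that add atoms: carbon monoxide, [C-]#[O+]
Why: Proposed new method: enantioselective desymmetrising ring-expansion carbonylation of a prochiral 3-substituted oxetane. The cationic trivalent-chromium salen Lewis acid binds the oxetane oxygen and [Co(CO)4]− (cobalt in the minus-one oxidation state) opens one of the two enantiotopic C–O bonds by SN2 attack at CH2; this is the enantio-determining event, the chiral salen pocket exposing only one methylene. The alkyl–cobalt then undergoes migratory insertion of CO (a 1,2-shift of the alkyl group onto CO) and the chromium alkoxide closes on the acyl–cobalt to release the five-membered lactone; the oxetane C3 is untouched and becomes the (R)-configured C4. Closest known reaction types: Lewis acid/[Co(CO)4]− ring-expansion carbonylation of epoxides to β-lactones (including enantioselective desymmetrisation of meso-epoxides) and of oxetane itself to γ-butyrolactone without stereocontrol, and chiral-acid-catalysed desymmetrising openings of 3-substituted oxetanes by nucleophiles.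

**Step 7**
Reactants: 13 (4R)-4-{[3-methoxy-4-(2,2-dimethylpropanoyloxy)phenyl]methyl}oxolan-2-one; 6 3,4,5-trimethoxybenzaldehyde
Product: 14 (3S,4R)-3-[hydroxy(3,4,5-trimethoxyphenyl)methyl]-4-{[3-methoxy-4-(2,2-dimethylpropanoyloxy)phenyl]methyl}oxolan-2-one (3,4-trans; both carbinol epimers)
Conditions: LiN(SiMe3)2 (1.1 equiv), THF, −78 °C; then 6, −78 °C; AcOH quench at −78 °C
Reagents that add atoms: none
Why: Lithium enolate aldol addition in which the aldehyde approaches anti to the C4 arylmethyl group, giving the 3,4-trans lactone and thereby the future C3; the carbinol centre forms as an epimer mixture that converges in step 8.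

**Step 8**
Reactants: 14 (3S,4R)-3-[hydroxy(3,4,5-trimethoxyphenyl)methyl]-4-{[3-methoxy-4-(2,2-dimethylpropanoyloxy)phenyl]methyl}oxolan-2-one
Product: 16 [(2S,3R,4R)-4-[(4-hydroxy-3-methoxyphenyl)methyl]-2-(3,4,5-trimethoxyphenyl)oxolan-3-yl]methanol, via tetraol 15 (not isolated)
Conditions: LiAlH4 (3 equiv), THF, 0 °C to rt; then 2 M aq HCl to pH 1, 40 °C
Reagents that add atoms: none
Why: LiAlH4 reduces the lactone to the 1,4-diol and cleaves the pivalate; in acid the trimethoxybenzylic alcohol ionises and the cation is trapped 5-exo by the hydroxymethyl oxygen on the benzyl-bearing carbon (SN1 cycloetherification). The aryl group settles trans to the adjacent CH2OH, so both carbinol epimers give the 2,3-trans-3,4-cis oxolane (the trans lactone maps onto 3,4-cis because the new ring closes through the carbinol carbon).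

## Compound list

1 | 4-methylphenol (p-cresol) | Cc1ccc(O)cc1 | starting material
2 | 2,6-dibromo-4-methylphenol | Cc1cc(Br)c(O)c(Br)c1 | intermediate
3 | 2,6-dibromo-4-(dibromomethyl)phenol | BrC(Br)c1cc(Br)c(O)c(Br)c1 | intermediate
4 | 3,5-dibromo-4-hydroxybenzaldehyde | O=Cc1cc(Br)c(O)c(Br)c1 | intermediate
5 | sodium 4-formyl-2,6-dimethoxyphenolate | [Na+].[O-]c1c(OC)cc(C=O)cc1OC | intermediate
6 | 3,4,5-trimethoxybenzaldehyde | COc1cc(C=O)cc(OC)c1OC | intermediate
7 | 2-bromophenol | Oc1ccccc1Br | starting material
8 | 2-methoxyphenol | COc1ccccc1O | intermediate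
9 | 4-bromo-2-methoxyphenol | COc1cc(Br)ccc1O | intermediate
10 | 4-bromo-2-methoxyphenyl 2,2-dimethylpropanoate | COc1cc(Br)ccc1OC(=O)C(C)(C)C | intermediate
11 | 3-(bromomethyl)oxetane | BrCC1COC1 | starting material
12 | 3-{[3-methoxy-4-(2,2-dimethylpropanoyloxy)phenyl]methyl}oxetane | COc1cc(CC2COC2)ccc1OC(=O)C(C)(C)C | intermediate
13 | (4R)-4-{[3-methoxy-4-(2,2-dimethylpropanoyloxy)phenyl]methyl}oxolan-2-one | O=C1C[C@@H](Cc2ccc(OC(=O)C(C)(C)C)c(OC)c2)CO1 | intermediate
14 | (3S,4R)-3-[hydroxy(3,4,5-trimethoxyphenyl)methyl]-4-{[3-methoxy-4-(2,2-dimethylpropanoyloxy)phenyl]methyl}oxolan-2-one (both carbinol epimers) | O=C1OC[C@H](Cc2ccc(OC(=O)C(C)(C)C)c(OC)c2)[C@H]1C(O)c1cc(OC)c(OC)c(OC)c1 | intermediate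
15 | (2R,3R)-2-[hydroxy(3,4,5-trimethoxyphenyl)methyl]-3-[(4-hydroxy-3-methoxyphenyl)methyl]butane-1,4-diol (both carbinol epimers) | OC[C@H](Cc1ccc(O)c(OC)c1)[C@H](CO)C(O)c1cc(OC)c(OC)c(OC)c1 | intermediate
16 | [(2S,3R,4R)-4-[(4-hydroxy-3-methoxyphenyl)methyl]-2-(3,4,5-trimethoxyphenyl)oxolan-3-yl]methanol | COc1cc(C[C@H]2CO[C@H](c3cc(OC)c(OC)c(OC)c3)[C@H]2CO)ccc1O | target

## Step count and risks

Total steps: 8. Longest linear sequence: 6 steps (steps 3 to 8, from 2-bromophenol 7).

**Step 6 (the proposed carbonylation).** Risks are low enantioselectivity, Lewis-acid-induced oxetane polymerisation, or isomerisation to the homoallylic alcohol. The fallback uses known chemistry and keeps a ring expansion. It sets out from 10: the aryl bromide is coupled under the conditions of step 5 with purchased 3-(bromomethyl)cyclobutan-1-one (O=C1CC(CBr)C1, seven non-hydrogen atoms) to give 3-{[3-methoxy-4-(2,2-dimethylpropanoyloxy)phenyl]methyl}cyclobutan-1-one F1. This prochiral ketone is ring-expanded by a catalytic asymmetric Baeyer–Villiger oxidation (Sc(OTf)3 with a chiral N,N'-dioxide ligand, mCPBA, EtOAc, −20 °C; ligand antipode chosen for the R lactone). The fallback comes back to the route at 13.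

**Step 5 (cross-electrophile coupling).** Risks are homocoupling of either bromide and halide-induced opening of the oxetane by the zinc salts. The fallback sets out from 10 and replaces the reductive coupling by a two-electron cross-coupling. Purchased 3-methylideneoxetane (C=C1COC1) is hydroborated with 9-BBN-H (THF, rt) to 9-(oxetan-3-ylmethyl)-9-borabicyclo[3.3.1]nonane F2. This undergoes B-alkyl Suzuki–Miyaura coupling with 10 (Pd(dppf)Cl2, K3PO4, THF/H2O, 60 °C), coming back to the route at 12.

**Step 8 (one-pot reduction and cyclisation).** The risk is that the benzylic cation is captured by the free-phenol ring (Friedel–Crafts closure to an aryltetralin) instead of by oxygen, or that cyclisation is incomplete in aqueous acid. The fallback sets out from 14 and closes the oxolane before the reduction, while the arene is still deactivated as its pivalate. Compound 14 is stirred in methanolic HCl (from AcCl in MeOH, 40 °C); the lactone opens to the hydroxy methyl ester and its primary OH traps the benzylic cation. This gives methyl (2S,3S,4R)-4-{[3-methoxy-4-(2,2-dimethylpropanoyloxy)phenyl]methyl}-2-(3,4,5-trimethoxyphenyl)oxolane-3-carboxylate F3. Any phenol from partial loss of the pivalate is carried along. LiAlH4 (THF, 0 °C) then reduces the ester and the pivalate, coming back to the route at 16.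

## Further compounds

F1 | step 6 | 3-{[3-methoxy-4-(2,2-dimethylpropanoyloxy)phenyl]methyl}cyclobutan-1-one | COc1cc(CC2CC(=O)C2)ccc1OC(=O)C(C)(C)C
F2 | step 5 | 9-(oxetan-3-ylmethyl)-9-borabicyclo[3.3.1]nonane | C(C1COC1)B1C2CCCC1CCC2
F3 | step 8 | methyl (2S,3S,4R)-4-{[3-methoxy-4-(2,2-dimethylpropanoyloxy)phenyl]methyl}-2-(3,4,5-trimethoxyphenyl)oxolane-3-carboxylate | COc1cc(C[C@H]2CO[C@H](c3cc(OC)c(OC)c(OC)c3)[C@H]2C(=O)OC)ccc1OC(=O)C(C)(C)C
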